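Readings and results were computed for substances that don't exist; noise was put on by code.

5 questions stand over 4 flasks. Two people dispute one of them: west, held at 25 °C for 25 min and then at −25 °C.

the same everywhere: E 16 mM

|  | Z | L | temperature | remark | time |
|---|---|---|---|---|---|
| midnight | 0.80 M | 0.020 M | −30 °C | run made earlier |  |
| dusk | 0.80 M | 0.030 M | 0 °C | run made earlier |  |
| spring | 1.2 M | 0.040 M | −30 °C | run made earlier |  |
| east | 0.80 M | 0.0400 M | 25 °C |  | 2.0 h |
| south-west | 0.80 M | 0.0400 M | −25 °C |  | 2.0 h |
| west | 0.80 M | 0.0400 M |  | at 25 °C until 25 min, from then on at −25 °C | 2.0 h |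
| south | 0.80 M | 0.0400 M | 0 °C |  | 2.0 h |

- midnight (time / h: G / %): 10.0: 0.5; 20.0: 2.8; 30.0: 2.1; 40.0: 4.4
- dusk (time / h: G / %): 0.667: 4.9; 1.33: 11.9; 3.00: 25.4; 8.00: 65.7
- spring (time / h: G / %): 5.00: 0.2; 12.0: 1.1; 25.0: 1.7; 40.0: 3.2

(readings scatter by 0.5 percentage points)

- the flask with the highest amount of G, in percent of the Z charged ("all alike" if they lie within 1.5 percentage points) (east / south-west / west / south / all alike)
- final G, as a percentage of the Z charged, in east
- final G, as a percentage of the Z charged, in south-west
- final G, as a percentage of the Z charged, in west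
- final G, as a percentage of the Z charged, in south

- the earlier runs were read with a standard deviation of 0.5 percentage points
- a reading or a percentage of G counts all its forms, free or not

In the dusk run G climbs along a nearly straight line (zero order in Z) up to 65.7%, so I freeze the rate and count it per E. The dusk reading gives 4.11 h⁻¹ (a turnover rate) at 0 °C, and the midnight reading gives 0.0550 h⁻¹ at −30 °C. The spring run, with twice the L of midnight, reads 0.0600 h⁻¹, so I leave L out. The two temperatures give an activation energy of 79.4 kJ mol⁻¹, which carries the rate beyond the readings to 77.0 h⁻¹ at 25 °C and 0.121 h⁻¹ at −25 °C.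

The first person counts. The number of turns each E makes in the warm stage, warm rate times warm time, is 32.1. That is fewer than the 50.0 turns that [Z]/[E] offers, so Z outlasts the warm stage in west. With the cold stage added, G comes to 64.5%.

The second person says a flask's yield follows its share of the time. West spends 20.8% of its time warm, so it gets about that share of the charge. The first replies that the frozen rate, as an estimate, puts east through its [Z]/[E] turns in 39.0 min of its 2.0 h, so on this count the yield of east does not follow its share of the time. The second replies that no reading has seen the warm rate.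

I side with the count: east ends where its Z ends, south-west reaches 0.485% and south 16.4%.

The forecast takes the same side, with east highest, east 99%, south-west 0.5%, west 66% and south 17%, on the grounds that “25 min at about 155 %/h gives about 65%”, a little above my figure.

The simulation gives east 95.0%, south-west 0.497%, west 54.9% and south 16.8%, so east holds most. West lies 9.6 percentage points under the count and 34 points over the share of time, so the count stands nearer. The share of time matches the count for a flask still on its straight line at the asked time, and east was not, with 93.4% of G by 1.00 h.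

    X → D (k = 0.630 s⁻¹, Ea = 63.0 kJ mol⁻¹)
    D → E + G (k = 0.0230 s⁻¹, Ea = 79.0 kJ mol⁻¹)
    Z + E ⇌ X (K = 1.00 L mol⁻¹, k = 0.320 L mol⁻¹ s⁻¹, Ea = 47.0 kJ mol⁻¹, ΔH = −45.0 kJ mol⁻¹)
    E + G ⇌ J (K = 5.10 L mol⁻¹, k = 4.00 × 10⁻⁴ L mol⁻¹ s⁻¹, Ea = 57.0 kJ mol⁻¹, ΔH = −61.0 kJ mol⁻¹)
    Z + L → Q (k = 0.00720 L mol⁻¹ s⁻¹, Ea = 64.0 kJ mol⁻¹)
    (constants at 25 °C)

West's 54.9% of G means 27.4 turns per E, against the 32.1 counted for its warm stage. A neighbour of west is charged with 0.0096 M of E, everything else held. Multiplying turns by [E]/[Z] gives 38.5% of G for this neighbour with the first count, and 32.9% with west's own. The neighbour flask ends at 34.1% of G, with 60% of the Z charged still free at 2.00 h.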